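**Retrosynthetic overview**
1. Feature: the central ring (ring B) carries C1–OAr, C2–OH, C3–Br, C4–OAr, C5–OH and C6–Br. The para pair C2–O/C5–O is a hydroquinone. Ring B therefore maps onto a cyclohexane-1,4-dione whose α-carbons C1 and C4 already hold the aryloxy groups and whose two methylene carbons C3 and C6 are the future C–Br carbons.
2. Backwards from the target: the two O–CH3 bonds on rings A and C (BBr3), then the quinone/hydroquinone redox pair (Na2S2O4). Next, in one operation, come the C3–Br and C6–Br bonds together with the aromaticity of ring B (Br2), which leads back to cis-2,5-bis(aryloxy)cyclohexane-1,4-dione.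
3. The C1–O and C4–O bonds are made at sp3 carbon by two trans-diaxial epoxide openings on a ring taken from cyclohexa-1,4-diene. The second oxirane is placed syn to the first hydroxyl by directed epoxidation, because the Fürst–Plattner rule then sends the second aryloxide to the carbon para to the first. An anti oxirane would send it to the meta carbon.
4. Rings: no carbocycle is built. Rings A and C are identical and come from 3,5-dibromo-4-hydroxybenzaldehyde with all three bromines in place. Ring B is bought as a six-membered carbocycle, carries two transient oxiranes (steps 4 and 6) and is aromatised last.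

Key step: step 9

Assumption: the four chiral cyclohexane intermediates between the first epoxide opening and the dione are racemic, and each SMILES shows one enantiomer. The target is achiral, so only relative configuration matters.

**Step 1**
Reactants: 1 3,5-dibromo-4-hydroxybenzaldehyde
Product: 2 3,5-dibromo-4-methoxybenzaldehyde
Conditions: MeI (1.5 equiv), K2CO3 (1.5 equiv), DMF, rt
Reagents that add atoms: iodomethane, CI
Why: Williamson O-methylation of an acidic, di-ortho-brominated phenoxide with a small electrophile, under which the aldehyde is inert.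

**Step 2**
Reactants: 2 3,5-dibromo-4-methoxybenzaldehyde
Product: 4 3,5-dibromo-4-methoxyphenol, via 3,5-dibromo-4-methoxyphenyl formate 3 (not isolated)
Conditions: mCPBA (1.5 equiv), CH2Cl2, 40 °C; then MeOH, cat. HCl, rt
Reagents that add atoms: 3-chloroperoxybenzoic acid (mCPBA), OOC(=O)c1cccc(Cl)c1
Why: Baeyer–Villiger oxidation in which the para-methoxyaryl group migrates in preference to hydride to give formate 3, whose acid-catalysed methanolysis frees the phenol without touching C–Br or O–CH3 bonds.

**Step 3**
Reactants: 4 3,5-dibromo-4-methoxyphenol; 5 bromine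
Product: 6 2,3,5-tribromo-4-methoxyphenol
Conditions: Br2 (1.0 equiv), AcOH–CH2Cl2, 0 °C → rt
Reagents that add atoms: bromine (5), BrBr
Why: Electrophilic aromatic bromination directed by the free OH to one of its two equivalent ortho carbons (para is blocked by OMe), held at the tribromide by the single equivalent of Br2 and by the deactivation from the third bromine.

**Step 4**
Reactants: 7 cyclohexa-1,4-diene
Product: 8 7-oxabicyclo[4.1.0]hept-3-ene (monoepoxide, cis-fused, meso)
Conditions: mCPBA (1.0 equiv), 7 (1.5 equiv), CH2Cl2, 0 °C
Reagents that add atoms: 3-chloroperoxybenzoic acid (mCPBA), OOC(=O)c1cccc(Cl)c1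
Why: Prilezhaev epoxidation, a concerted syn addition that gives the cis-fused meso oxirane, with the excess of diene holding the reaction at the monoepoxide.

**Step 5**
Reactants: 8 7-oxabicyclo[4.1.0]hept-3-ene; 6 2,3,5-tribromo-4-methoxyphenol
Product: 9 rac-(1R,6R)-6-(2,3,5-tribromo-4-methoxyphenoxy)cyclohex-3-en-1-ol (OH and OAr trans)
Conditions: 8 (1.3 equiv), Cs2CO3 (10 mol %), DMF, 100 °C, sealed tube
Reagents that add atoms: none
Why: Base-catalysed SN2 phenolysis of a meso epoxide, in which backside attack sets the trans relationship of OAr and OH (racemate) and the weakly basic aryloxide should not trigger base-induced isomerisation of the allylic epoxide.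

**Step 6**
Reactants: 9 rac-(1R,6R)-6-(2,3,5-tribromo-4-methoxyphenoxy)cyclohex-3-en-1-ol
Product: 10 rac-(1S,3R,4R,6R)-4-(2,3,5-tribromo-4-methoxyphenoxy)-7-oxabicyclo[4.1.0]heptan-3-ol (oxirane cis to OH, trans to OAr)
Conditions: VO(acac)2 (3 mol %), t-BuOOH (1.5 equiv, decane), toluene, rt → 40 °C
Reagents that add atoms: tert-butyl hydroperoxide, CC(C)(C)OO
Why: Vanadium-catalysed hydroxyl-directed epoxidation of a homoallylic cyclohexenol, in which the vanadium alkoxide delivers oxygen to the face that bears the OH (the aryloxy group shields the other face), so both new stereocentres place the oxirane cis to OH.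

**Step 7**
Reactants: 10 the epoxy alcohol of step 6; 6 2,3,5-tribromo-4-methoxyphenol
Product: 11 rac-(1R,2R,4R,5R)-2,5-bis(2,3,5-tribromo-4-methoxyphenoxy)cyclohexane-1,4-diol (C2-symmetric; both OAr on one face, both OH on the other)
Conditions: 6 (1.2 equiv), Cs2CO3 (20 mol %), DMF, 110 °C
Reagents that add atoms: none
Why: Fürst–Plattner (trans-diaxial) SN2 epoxide opening, in which the half-chair with OH and OAr equatorial offers the axial trajectory anti to the oxirane only at C1 of the oxabicycle (para to C4–OAr), whereas attack at C6 would need the diaxial conformer and a syn-axial clash with the aryloxy group; inversion at C1 sets the new OAr trans to the new OH.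

**Step 8**
Reactants: 11 rac-(1R,2R,4R,5R)-2,5-bis(2,3,5-tribromo-4-methoxyphenoxy)cyclohexane-1,4-diol
Product: 12 rac-(2R,5R)-2,5-bis(2,3,5-tribromo-4-methoxyphenoxy)cyclohexane-1,4-dione (cis)
Conditions: Dess–Martin periodinane (2.6 equiv), CH2Cl2, 0 °C → rt; base-free work-up (dilution, filtration through a short silica pad), used at once
Reagents that add atoms: none
Why: Dess–Martin oxidation of two secondary alcohols under neutral to weakly acidic conditions, so the β-aryloxy ketone never meets a base; the carbinol stereocentres disappear and the two C–OAr centres remain cis.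

**Step 9**
Reactants: 12 rac-(2R,5R)-2,5-bis(2,3,5-tribromo-4-methoxyphenoxy)cyclohexane-1,4-dione; 5 bromine
Product: 15 2,5-dibromo-3,6-bis(2,3,5-tribromo-4-methoxyphenoxy)-1,4-benzoquinone, via 2,5-bis(aryloxy)benzene-1,4-diol 13 (not isolated), via 2,5-bis(aryloxy)-1,4-benzoquinone 14 (not isolated)
Conditions: Br2 (6 equiv), HBr in AcOH (5 mol %), AcOH–CH2Cl2, 12 added slowly to the Br2 solution at 0 °C, then 40 °C, dark
Reagents that add atoms: bromine (5), BrBr
Why: Acid-catalysed enolisation of either ketone of 12 (towards CH2 or towards CH–OAr), capture of the enol by Br2 and loss of HBr (the new bromide always sits β to the other carbonyl) give an ene-dione that tautomerises to hydroquinone 13; a second Br2 oxidises 13 to quinone 14, whose C3 and C6 are the β-carbons of two aryl enol ethers and take up bromine by addition–elimination (bromination of 13 before its oxidation leads to the same product), so four Br2 are used, six HBr are released and the C3–Br and C6–Br bonds are formed. The closest known reaction types are the bromine-mediated dehydrogenative aromatisation of cyclohexane-1,4-diones and the addition–elimination bromination of 2,5-dialkoxy-1,4-benzoquinones, here run in one flask. No ring is closed and no stereocentre is created; the two stereocentres of 12 are erased, so its cis configuration and any epimerisation have no consequence. The chemoselectivity needed is bromination of the enol ahead of β-loss of the aryloxy group: acid-catalysed ketone halogenation is limited by enolisation because halogen capture of the enol is much faster than its other fates, inverse addition keeps Br2 in excess over every enol formed, and without base there is no enolate for E1cB expulsion (2,5-dihalocyclohexane-1,4-diones, which hold a better β-leaving group, can be handled in such media). The site selectivity needed is ring B over rings A and C: each outer ring carries three bromines, a methoxy group twisted out of conjugation by two ortho bromines and an ether oxygen drained by the keto or quinone carbon, so its single C–H should stay untouched without a Lewis acid, while C3 and C6 are the only free positions of ring B.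

**Step 10**
Reactants: 15 2,5-dibromo-3,6-bis(2,3,5-tribromo-4-methoxyphenoxy)-1,4-benzoquinone
Product: 16 2,5-dibromo-3,6-bis(2,3,5-tribromo-4-methoxyphenoxy)benzene-1,4-diol
Conditions: Na2S2O4 (3 equiv), EtOAc–H2O, rt, N2
Reagents that add atoms: none
Why: Dithionite reduction of a quinone to its hydroquinone, fast enough in a two-phase system that the vinylogous-ester C–OAr bonds are not hydrolysed, with aryl bromides and methyl ethers inert.

**Step 11**
Reactants: 16 2,5-dibromo-3,6-bis(2,3,5-tribromo-4-methoxyphenoxy)benzene-1,4-diol
Product: 17 2,5-dibromo-3,6-bis(2,3,5-tribromo-4-hydroxyphenoxy)benzene-1,4-diol (target, CNP0163357.0)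
Conditions: BBr3 (6 equiv), CH2Cl2, −78 °C → rt; then H2O, 0 °C
Reagents that add atoms: none
Why: Lewis-acid cleavage of aryl methyl ethers, in which BBr3 binds the methoxy oxygen and bromide attacks the methyl carbon (SN2); diaryl ether bonds offer no sp3 carbon and survive, and hydrolysis of the aryl borates frees all four OH groups.

**Compound list**
1 | 3,5-dibromo-4-hydroxybenzaldehyde | O=Cc1cc(Br)c(O)c(Br)c1 | starting material
2 | 3,5-dibromo-4-methoxybenzaldehyde | O=Cc1cc(Br)c(OC)c(Br)c1 | intermediate
3 | 3,5-dibromo-4-methoxyphenyl formate | O=COc1cc(Br)c(OC)c(Br)c1 | intermediate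
4 | 3,5-dibromo-4-methoxyphenol | Oc1cc(Br)c(OC)c(Br)c1 | intermediate
5 | bromine | BrBr | starting material
6 | 2,3,5-tribromo-4-methoxyphenol | Oc1cc(Br)c(OC)c(Br)c1Br | intermediate
7 | cyclohexa-1,4-diene | C1=CCC=CC1 | starting material
8 | 7-oxabicyclo[4.1.0]hept-3-ene (meso, cis-fused) | C1=CC[C@H]2O[C@H]2C1 | intermediate
9 | rac-(1R,6R)-6-(2,3,5-tribromo-4-methoxyphenoxy)cyclohex-3-en-1-ol (one enantiomer drawn) | O[C@@H]1CC=CC[C@H]1Oc1cc(Br)c(OC)c(Br)c1Br | intermediate
10 | rac-(1S,3R,4R,6R)-4-(2,3,5-tribromo-4-methoxyphenoxy)-7-oxabicyclo[4.1.0]heptan-3-ol (one enantiomer drawn) | O[C@@H]1C[C@@H]2O[C@@H]2C[C@H]1Oc1cc(Br)c(OC)c(Br)c1Br | intermediate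
11 | rac-(1R,2R,4R,5R)-2,5-bis(2,3,5-tribromo-4-methoxyphenoxy)cyclohexane-1,4-diol (one enantiomer drawn) | O[C@@H]1C[C@@H](Oc2cc(Br)c(OC)c(Br)c2Br)[C@H](O)C[C@H]1Oc1cc(Br)c(OC)c(Br)c1Br | intermediate
12 | rac-(2R,5R)-2,5-bis(2,3,5-tribromo-4-methoxyphenoxy)cyclohexane-1,4-dione (cis; one enantiomer drawn) | O=C1C[C@@H](Oc2cc(Br)c(OC)c(Br)c2Br)C(=O)C[C@H]1Oc1cc(Br)c(OC)c(Br)c1Br | intermediate
13 | 2,5-bis(2,3,5-tribromo-4-methoxyphenoxy)benzene-1,4-diol | COc1c(Br)cc(Oc2cc(O)c(Oc3cc(Br)c(OC)c(Br)c3Br)cc2O)c(Br)c1Br | intermediate
14 | 2,5-bis(2,3,5-tribromo-4-methoxyphenoxy)-1,4-benzoquinone | COc1c(Br)cc(OC2=CC(=O)C(Oc3cc(Br)c(OC)c(Br)c3Br)=CC2=O)c(Br)c1Br | intermediate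
15 | 2,5-dibromo-3,6-bis(2,3,5-tribromo-4-methoxyphenoxy)-1,4-benzoquinone | COc1c(Br)cc(OC2=C(Br)C(=O)C(Oc3cc(Br)c(OC)c(Br)c3Br)=C(Br)C2=O)c(Br)c1Br | intermediate
16 | 2,5-dibromo-3,6-bis(2,3,5-tribromo-4-methoxyphenoxy)benzene-1,4-diol | COc1c(Br)cc(Oc2c(O)c(Br)c(Oc3cc(Br)c(OC)c(Br)c3Br)c(O)c2Br)c(Br)c1Br | intermediate
17 | 2,5-dibromo-3,6-bis(2,3,5-tribromo-4-hydroxyphenoxy)benzene-1,4-diol | Oc1c(Br)cc(Oc2c(O)c(Br)c(Oc3cc(Br)c(O)c(Br)c3Br)c(O)c2Br)c(Br)c1Br | target

**Total step count:** 11
**Longest linear sequence:** 10 steps (1 → 17 through steps 1, 2, 3, 5, 6, 7, 8, 9, 10, 11)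

**Steps most likely to fail**

**Step 9.**
- What may go wrong: the enol or the ene-dione may expel an aryloxy group before bromine arrives, so that ring B aromatises without oxidant and keeps only one ether. Accumulating HBr may exchange aryloxy for bromide on the quinone. Slow bromination of the outer-ring C–H may also set in.
- Fallback: ring B is bought at the quinone level and the ethers are made by addition–elimination. It sets out from 6.
- Two equivalents of 6 are deprotonated with K2CO3 in MeCN and added to commercial tetrabromo-1,4-benzoquinone (O=C1C(Br)=C(Br)C(=O)C(Br)=C1Br) at 0 °C → rt.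
- The first substitution gives 2,3,5-tribromo-6-(2,3,5-tribromo-4-methoxyphenoxy)-1,4-benzoquinone F1. Its aryloxy group deactivates, as a vinylogous ester, the carbonyl it is conjugated with, so the second aryloxide adds β to the other carbonyl, at the carbon para to the first ether. This is the known 2,5-pattern of tetrahaloquinones with aryloxides.
- The route is rejoined at 15.

**Step 8.**
- What may go wrong: β-elimination of the aryloxy group, with aromatisation, during oxidation, work-up or contact with silica.
- Fallback: the dione is never isolated. It sets out from 11.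
- The diol is exposed to bromine generated continuously from NaBrO3 and HBr in AcOH, a system known to oxidise secondary alcohols to ketones and hydroquinones to quinones.
- The dione is then fed at low stationary concentration into the same bromination cascade, and HBr is recycled instead of accumulating.
- Steps 8 and 9 merge and the route is rejoined at 15. This fallback makes no compound outside the list (F0).

**Step 7.**
- What may go wrong: sluggish opening of the cyclohexene oxide by the ortho-brominated, weakly nucleophilic aryloxide, with thermal degradation or erosion of regioselectivity at the temperature needed.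
- Fallback: the C–O bond is made first and the ortho bromine is added afterwards. It sets out from 10 and 4.
- The unhindered and more nucleophilic phenol 4 opens 10 under the same base catalysis and the same Fürst–Plattner control. This gives rac-(1R,2R,4R,5R)-2-(3,5-dibromo-4-methoxyphenoxy)-5-(2,3,5-tribromo-4-methoxyphenoxy)cyclohexane-1,4-diol F2.
- NBS (1 equiv) in MeCN then brominates the dibromo ring at one of its two equivalent carbons ortho to the alkyl aryl ether oxygen, while the tribromo ring stays inert.
- The route is rejoined at 11.

**Further compounds**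
F1 | step 9 | 2,3,5-tribromo-6-(2,3,5-tribromo-4-methoxyphenoxy)-1,4-benzoquinone | COc1c(Br)cc(OC2=C(Br)C(=O)C(Br)=C(Br)C2=O)c(Br)c1Br
F0 | step 8 | none | none
F2 | step 7 | rac-(1R,2R,4R,5R)-2-(3,5-dibromo-4-methoxyphenoxy)-5-(2,3,5-tribromo-4-methoxyphenoxy)cyclohexane-1,4-diol | O[C@@H]1C[C@@H](Oc2cc(Br)c(OC)c(Br)c2)[C@H](O)C[C@H]1Oc1cc(Br)c(OC)c(Br)c1Br
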